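**Assumptions**
- The guaiacyl phenol is carried as its benzyl ether. 4-(Benzyloxy)-3-methoxyphenylacetic acid (**8**) is commercial.
- The syringyl phenol stays free because it is needed to form the p-quinone methide.
- I take the facial selectivity of each aminocatalyst from the known sense of induction of diarylprolinol silyl ethers. Both catalyst enantiomers would be screened to confirm the assignment.

## Retrosynthetic overview
1. Target **1** comes from benzyl ether **2** by hydrogenolysis. **2** comes from primary alcohol **3** by chemoselective (lipase) acetylation of the primary OH. **3** comes from aldehyde **4** by NaBH4 reduction.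
2. **4** is disconnected at C7'–C8'. Enamine α-benzylation of (3S)-aldehyde **5** with the p-quinone methide derived from syringyl alcohol **6** sets C8'.
3. **5** is disconnected at C7–C8. Organo-photoredox decarboxylative benzylation of crotonaldehyde **7** with arylacetic acid **8** sets the first stereocenter, C8.
4. The molecule is acyclic, so no rings are formed. C8 is set first, then C8' under catalyst control.

## Route

**Step 1**
Reactants: **7** crotonaldehyde ((E)-but-2-enal); **8** 4-(benzyloxy)-3-methoxyphenylacetic acid
Product: **5** (3S)-4-[4-(benzyloxy)-3-methoxyphenyl]-3-methylbutanal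
Conditions: **9** (S)-diphenylprolinol TMS ether (20 mol%), **10** 4CzIPN (2 mol%), K2HPO4 (0.5 equiv), **7** (3 equiv), **8** (1 equiv), DMSO, 455 nm blue LEDs, rt, 24 h
Reagents that add atoms: none (CO2 is lost)
Why: Iminium-ion radical conjugate addition under photoredox catalysis. The (E)-crotonyl iminium ion of **9** is s-trans, and the benzylic radical adds to its β-carbon on the face opposite the bulky diarylsilyloxymethyl group. With the (S)-catalyst this face gives the S configuration at C3 (C8 of the target).
Proposed new method: excited 4CzIPN oxidises the arylacetate (carboxylate or electron-rich arene) and CO2 is lost to give the nucleophilic ArCH2• radical. The radical adds to the iminium β-carbon, and the resulting α-iminium radical (the enamine radical cation) is reduced by 4CzIPN•– to the neutral enamine. Hydrolysis then releases aldehyde **5**, so the cycle is redox-neutral. The closest known reactions are photoredox decarboxylative Giese additions and radical conjugate additions to enal-derived iminium ions with other radical sources. Electron-rich benzylic radicals from arylacetic acids adding to a β-methyl enal iminium have not been shown.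

**Step 2**
Reactants: **5**; **6** syringyl alcohol (4-hydroxy-3,5-dimethoxybenzyl alcohol, 2 equiv)
Product: **4** (2R,3S)-4-[4-(benzyloxy)-3-methoxyphenyl]-2-[(4-hydroxy-3,5-dimethoxyphenyl)methyl]-3-methylbutanal
Conditions: **11** (R)-diphenylprolinol TMS ether (20 mol%), TFA (20 mol%), MeCN/HFIP 4:1, 50 °C, 24 h. The reaction mixture is taken directly into Step 3 without isolating the aldehyde.
Reagents that add atoms: none (water is lost)
Why: Enamine catalysis with a p-quinone methide, a 1,6-conjugate addition of the SN1 type. Acid and HFIP ionise **6** to the 2,6-dimethoxy-p-quinone methide, which the (E)-s-trans enamine of **5** traps on the face opposite the bulky group. The (R)-catalyst gives the R configuration at the new α-centre (C8'). That is catalyst control, and it should be matched with the existing 3S centre.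

**Step 3**
Reactants: **4**
Product: **3** (2R,3S)-4-[4-(benzyloxy)-3-methoxyphenyl]-2-[(4-hydroxy-3,5-dimethoxyphenyl)methyl]-3-methylbutan-1-ol
Conditions: the Step 2 mixture is diluted with MeOH/THF 1:1, then NaBH4 (3 equiv, enough to neutralise TFA and reduce) is added at 0 °C, 20 min
Reagents that add atoms: none (only H is added)
Why: Chemoselective 1,2-reduction of the aldehyde (NaBH4 reduction). Reducing the aldehyde without isolation avoids epimerisation of the α-stereocentre, and the benzyl ether and phenol are untouched.

**Step 4**
Reactants: **3**; **12** vinyl acetate (5 equiv)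
Product: **2** (2R,3S)-4-[4-(benzyloxy)-3-methoxyphenyl]-2-[(4-hydroxy-3,5-dimethoxyphenyl)methyl]-3-methylbutyl acetate
Conditions: CAL-B (Novozym 435), MTBE, 30 °C, 16 h
Reagents that add atoms: vinyl acetate, C=COC(C)=O (delivers the acetyl group)
Why: Lipase-catalysed transesterification acylates the primary aliphatic OH and not the hindered 2,6-dimethoxyphenol. It is irreversible because vinyl alcohol tautomerises to acetaldehyde, and no stereocenter is touched.

**Step 5**
Reactants: **2**
Product: **1** target, (2R,3S)-2-[(4-hydroxy-3,5-dimethoxyphenyl)methyl]-4-(4-hydroxy-3-methoxyphenyl)-3-methylbutyl acetate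
Conditions: H2 (1 atm), 10% Pd/C, EtOAc/EtOH, rt, 4 h
Reagents that add atoms: none (only H is added)
Why: Hydrogenolysis of the aryl benzyl ether. The alkyl acetate, aryl methyl ethers, free syringyl phenol and both stereocenters are unaffected; the only by-product is toluene.

## Compound list
1 | (2R,3S)-2-[(4-hydroxy-3,5-dimethoxyphenyl)methyl]-4-(4-hydroxy-3-methoxyphenyl)-3-methylbutyl acetate | COc1cc(C[C@H](C)[C@H](COC(C)=O)Cc2cc(OC)c(O)c(OC)c2)ccc1O | target
2 | (2R,3S)-4-[4-(benzyloxy)-3-methoxyphenyl]-2-[(4-hydroxy-3,5-dimethoxyphenyl)methyl]-3-methylbutyl acetate | COc1cc(C[C@H](C)[C@H](COC(C)=O)Cc2cc(OC)c(O)c(OC)c2)ccc1OCc1ccccc1 | intermediate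
3 | (2R,3S)-4-[4-(benzyloxy)-3-methoxyphenyl]-2-[(4-hydroxy-3,5-dimethoxyphenyl)methyl]-3-methylbutan-1-ol | COc1cc(C[C@H](C)[C@H](CO)Cc2cc(OC)c(O)c(OC)c2)ccc1OCc1ccccc1 | intermediate
4 | (2R,3S)-4-[4-(benzyloxy)-3-methoxyphenyl]-2-[(4-hydroxy-3,5-dimethoxyphenyl)methyl]-3-methylbutanal | COc1cc(C[C@H](C)[C@H](C=O)Cc2cc(OC)c(O)c(OC)c2)ccc1OCc1ccccc1 | intermediate
5 | (3S)-4-[4-(benzyloxy)-3-methoxyphenyl]-3-methylbutanal | COc1cc(C[C@H](C)CC=O)ccc1OCc1ccccc1 | intermediate
6 | syringyl alcohol (4-hydroxy-3,5-dimethoxybenzyl alcohol) | COc1cc(CO)cc(OC)c1O | starting material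
7 | crotonaldehyde ((E)-but-2-enal) | C/C=C/C=O | starting material
8 | 4-(benzyloxy)-3-methoxyphenylacetic acid | COc1cc(CC(=O)O)ccc1OCc1ccccc1 | starting material
9 | (S)-diphenylprolinol TMS ether (organocatalyst) | C[Si](C)(C)OC(c1ccccc1)(c1ccccc1)[C@@H]1CCCN1 | starting material
10 | 4CzIPN (2,4,5,6-tetra(carbazol-9-yl)isophthalonitrile, photocatalyst) | N#Cc1c(n2c3ccccc3c3ccccc32)c(C#N)c(n2c3ccccc3c3ccccc32)c(n2c3ccccc3c3ccccc32)c1n1c2ccccc2c2ccccc21 | starting material
11 | (R)-diphenylprolinol TMS ether (organocatalyst) | C[Si](C)(C)OC(c1ccccc1)(c1ccccc1)[C@H]1CCCN1 | starting material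
12 | vinyl acetate | C=COC(C)=O | starting material

## Totals
- Total steps: 5
- Longest linear sequence: 5 (Steps 2 and 3 are telescoped in one pot)

## Three steps most likely to fail
1. **Step 1 (proposed new).** Benzyl radical dimerisation, reduction of the iminium ion by 4CzIPN•–, or poor ee could lower the yield.
   Fallback using known chemistry: make the (E)-enal 4-aryl-3-methylbut-2-enal from 4-(benzyloxy)-3-methoxyphenylacetone by HWE olefination, DIBAL reduction and MnO2 oxidation. Then run an organocatalytic Hantzsch-ester transfer hydrogenation (imidazolidinone or chiral phosphoric acid catalyst) to give (S)-**5**.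
2. **Step 2.** The free syringyl quinone methide may oligomerise or alkylate the amine catalyst, or the diastereoselectivity may be poor.
   Fallback: oxidise **5** (Pinnick) to the acid and attach an Evans oxazolidinone. Alkylate with 4-benzyloxy-3,5-dimethoxybenzyl bromide (NaHMDS), then remove the auxiliary with LiBH4. Acetylate the primary alcohol and remove both benzyl groups by hydrogenolysis.
3. **Step 4.** The β-branched alcohol may convert slowly, or some phenol acylation may occur.
   Fallback: peracetylate with Ac2O/DMAP, then selectively cleave the aryl acetate with NH4OAc in aqueous MeOH, which leaves the alkyl acetate intact.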